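Compound numbers used below are those of the steps and of the compound list at the end.

## Analysis of the target

The target is a dihydrochalcone: a C(=O)–CH2–CH2 chain joins ring A, the benzene ring of a 2,2-dimethylchroman (O1, C2, C3, C4, C4a, C5 to C8, C8a), to ring B, a benzene ring with a free hydroxyl at C3', a methyl ether at C4' and a prenyl group at C5'. There is no stereocentre, and the only alkene carries two identical methyl groups, so no configuration has to be set or kept. Ring A is an acylphloroglucinol in which one of the three oxygens is the pyran oxygen O1 and the ketone carbon sits on C6, between the free hydroxyls at C5 and C7, and not on C8. The sensitive groups are the trisubstituted alkene (acid, electrophiles, hydrogenation), the tertiary alkyl aryl ether of the pyran ring, the oxidisable electron-rich phenols, and the single methyl ether on ring B, which must survive while every other phenolic oxygen ends free. The difficulty is regiochemical: electrophilic acylation of a 5,7-dioxygenated chroman does not choose reliably between C6 and C8, the three oxygens of ring A have to be told apart, and the last deprotection must not need a Lewis acid strong enough to harm the alkene or the ring B methyl ether. The strategy rests on the vicinal pair on ring A: the C5 hydroxyl and the ketone carbon on C6. Both bonds, C5–O and C6–C(=O), can be made in one event across a C5–C6 aryne by insertion into the acyl–oxygen bond of a carboxylic acid that already carries ring B and both methylene carbons.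

## Retrosynthetic reasoning

**25 to 24.** The last operation is the removal of two methoxymethyl (MOM) ethers, one on O7 of ring A and one on O3' of ring B. A methyl ether at C7 was rejected: it would have to be cleaved next to a ketone whose carbonyl oxygen is already tied up by the C5 hydroxyl, and the boron or aluminium halides that force such a cleavage also attack an acetal on ring B, the doubly flanked ring B methyl ether and the prenyl alkene. With an acetal on both oxygens the end game is a single mild acid methanolysis that leaves the methyl ether, the pyran ether and the alkene alone.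

**24 to 13 and 22 (through 23).** The C5–O bond and the C6–carbonyl bond are cut together. This is the most convergent cut available: all carbons of the chain and the whole of ring B arrive in acid 22, and the position of the acyl group is fixed by the geometry of aryne 23 and not by the directing effects of three competing oxygens. The forward reaction has to generate 23 from silyl triflate 13 with fluoride, add the carboxylate oxygen to C5 and not to C6, and let the resulting C6 aryl anion take the acyl group from oxygen before it is protonated. The pyran oxygen is already in place, so a 6-acyl versus 8-acyl question never arises.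

**13 to 11, 8 and 7.** The triflate is traced back to a secondary carbamate on O5 and the C6–Si bond to a directed ortho-metalation. The carbamate in 8 has only one free ortho position, C6 (the other is C4a), and that position also lies next to the C7 acetal oxygen, so the silyl group in 11 can only go where the aryne needs it. The carbamate is chosen as a secondary one because it can later be removed by amine base and exchanged for triflate in one flask. Carbamate 8 comes from phenol 7 by addition to an isocyanate.

**7 to 4, 3, 1 and 2.** Phenol 7 needs O7 protected and O5 free, two oxygens that are nearly equivalent in a plain chroman. A carbonyl at C4 solves this: in chromanone 3 the C5 hydroxyl is locked in a hydrogen bond and the C7 hydroxyl, para to the carbonyl, is the acidic one, so 4 forms selectively. The carbonyl is then removed by reductive deoxygenation through carbonate 5 and ortho-quinone methide 6. Chromanone 3 is cut at the C4–C4a and O1–C2 bonds to phloroglucinol 1 and unsaturated acid 2; since 1 is threefold symmetric, this annulation has only one outcome.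

**22 to 20 and 21.** The C5'–CH2 bond of the prenyl group is cut as a Suzuki–Miyaura coupling of aryl bromide 20 with allylboronate 21. It is placed last in the ring B sequence because an allylboronate would add to the aldehyde of the earlier intermediates, and because the alkene is then exposed to nothing but the coupling itself.

**20 to 19, 16 and 17; 16 to 15 and 14.** The two chain carbons next to ring B come from Meldrum's acid 17 by reductive Knoevenagel alkylation of aldehyde 16 to 19, then hydrolysis and decarboxylation to 20. This gives the saturated acid directly, with no catalytic hydrogenation that could remove bromine and no ester hydrolysis. Aldehyde 16 goes back to bromocatechol aldehyde 14 by two O-alkylations ordered by acidity: the C4 hydroxyl, para to the formyl group, is methylated first (15), and the remaining one is then protected.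

## Alternatives that were turned down

**Alternative 1:** The pyran ring is cut at O1–C2 and C3–C4. Forward, heating the phenolic Mannich base 3-[(dimethylamino)methyl]-4-hydroxy-2,6-dimethoxybenzaldehyde A2 expels the amine to give an ortho-quinone methide, which adds isobutene A3 in a [4+2] cycloaddition to give 5,7-dimethoxy-2,2-dimethylchroman-6-carbaldehyde A1.
- For it: the orientation of the cycloaddition is inherent (the CH2 terminus of A3 bonds to the methide carbon, the tertiary carbon to oxygen). The gem-dimethyl pyran forms in one step with the C6 carbon substituent already present. On ring construction it is shorter than the three steps (1 to 3) spent here.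
- Against it: A1 carries only one carbon of the chain, so a ring B organometallic still has to be added and the carbinol oxidised. A3 is a gas that needs a sealed vessel at high temperature, where the quinone methide can dimerise. Both C5 and C7 oxygens are methyl ethers flanking the future ketone, so two chelation-assisted demethylations are needed while the ring B methyl ether must stay; the second is slow once the first hydroxyl holds the carbonyl.
- Comparison: the chosen route makes the ketone and the free C5 hydroxyl in the same step and ends with one acetal cleavage.

**Alternative 2:** The C4–C4a bond is cut. Forward, a cationic phosphine complex of monovalent gold activates the terminal alkyne of the aryl 1,1-dimethylpropargyl ether 1-[2,6-dihydroxy-4-(2-methylbut-3-yn-2-yloxy)phenyl]-3-[3-hydroxy-4-methoxy-5-(3-methylbut-2-enyl)phenyl]propan-1-one A5, and the ortho carbon attacks to close the 2H-chromene 1-(5,7-dihydroxy-2,2-dimethyl-2H-chromen-6-yl)-3-[3-hydroxy-4-methoxy-5-(3-methylbut-2-enyl)phenyl]propan-1-one A4, which must then be saturated.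
- For it: it is the strongest of the three on step and protecting-group economy, since it works on the unprotected skeleton. Because the two ortho carbons of A5 are equivalent, the cyclisation has one regiochemical outcome, as secure as the aryne orientation here.
- Against it: A4 holds two alkenes, and the chromene C3=C4 bond must be reduced without touching the prenyl group. A cis-disubstituted styrenyl alkene next to a quaternary carbon and a trisubstituted alkene differ only in degree towards hydrogenation catalysts. Making A5 also needs one of four free phenols alkylated with a tertiary propargylic electrophile.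
- Comparison: the chosen route is longer, but the pyran ring is saturated from step 3 on and only one alkene is ever present.

**Alternative 3:** The two C2–CH3 bonds are cut. Forward, an excess of a methyl Grignard reagent adds twice to the lactone carbonyl of 6-bromo-5,7-dimethoxychroman-2-one A7 and opens it to 4-bromo-2-(3-hydroxy-3-methylbutyl)-3,5-dimethoxyphenol A6. Acid then recloses the ring to 6-bromo-5,7-dimethoxy-2,2-dimethylchroman A8, whose bromine is exchanged for lithium and acylated.
- For it: double Grignard addition to a lactone is about as reliable as chemistry gets, and the bromine marks C6 as firmly as the silyl triflate does here.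
- Against it: the ring is opened only to be closed again. Bromination of the dihydrocoumarin must choose C6, between two methoxy groups, over the less hindered C8. The end game again requires cleavage of two methyl ethers ortho to one ketone beside the ring B methyl ether and the prenyl group.
- Comparison: the chosen route carries more risk in its key step, but it avoids the demethylations and brings the ketone in with the C5 hydroxyl already free.

Key step: step 12

Remark on protecting groups and stereochemistry: the two phenols that must be masked during the aryne step (O7 of ring A and O3' of ring B) are both carried as methoxymethyl ethers so that one mild acid treatment ends the synthesis; no compound of the main route has a stereocentre.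

## Route

Step 1
Reactants: 1 phloroglucinol (benzene-1,3,5-triol); 2 3-methylbut-2-enoic acid
Product: 3 5,7-dihydroxy-2,2-dimethylchroman-4-one
Conditions: P2O5 in MeSO3H (1:10 by weight), 70 °C
Reagents that add atoms: none
Why: Friedel–Crafts acylation of the trihydric phenol by the activated unsaturated acid followed by intramolecular oxa-Michael addition closes the chromanone; 1 is threefold symmetric, so only one product can form.

Step 2
Reactants: 3 5,7-dihydroxy-2,2-dimethylchroman-4-one
Product: 4 5-hydroxy-7-(methoxymethoxy)-2,2-dimethylchroman-4-one
Conditions: MOMCl (1.1 equiv), K2CO3, acetone, 0 °C to rt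
Reagents that add atoms: chloromethyl methyl ether, COCCl
Why: Williamson-type O-alkylation; the C5 hydroxyl is held in a hydrogen bond to the C4 carbonyl, whereas the C7 hydroxyl, para to that carbonyl, is the acidic and accessible one, so one equivalent of the chloride should go to O7.

Step 3
Reactants: 4 5-hydroxy-7-(methoxymethoxy)-2,2-dimethylchroman-4-one
Product: 7 7-(methoxymethoxy)-2,2-dimethylchroman-5-ol, via ethyl aryl carbonate 5 (not isolated), via ortho-quinone methide 6 (not isolated)
Conditions: ClCO2Et, Et3N, THF, 0 °C; then NaBH4, H2O, 0 °C to rt
Reagents that add atoms: none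
Why: Reductive deoxygenation of an ortho-hydroxyaryl ketone through its O-ethoxycarbonyl derivative: hydride reduces the C4 ketone of 5, the carbonate shifts to the new benzylic oxygen and is expelled by the C5 phenoxide to give 6, and a second hydride adds to C4 of 6 to return the phenol; the basic medium leaves the MOM ether intact.

Step 4
Reactants: 7 7-(methoxymethoxy)-2,2-dimethylchroman-5-ol
Product: 8 7-(methoxymethoxy)-2,2-dimethylchroman-5-yl N-isopropylcarbamate
Conditions: i-PrNCO, Et3N (cat.), CH2Cl2, rt
Reagents that add atoms: isopropyl isocyanate, CC(C)N=C=O
Why: Base-catalysed addition of the phenol to the isocyanate gives the secondary carbamate, which will direct the metalation and later leave under mild amine base.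

Step 5
Reactants: 8 7-(methoxymethoxy)-2,2-dimethylchroman-5-yl N-isopropylcarbamate
Product: 11 7-(methoxymethoxy)-2,2-dimethyl-6-(trimethylsilyl)chroman-5-yl N-isopropylcarbamate, via N-silyl carbamate 9 (not isolated), via N-silyl 6-silyl carbamate 10 (not isolated)
Conditions: TBSOTf, TMEDA, Et2O, 0 °C to rt; n-BuLi, TMEDA, −78 °C; TMSCl, −78 °C to rt; aq. NaHSO4, 0 °C
Reagents that add atoms: chlorotrimethylsilane, C[Si](C)(C)Cl
Why: Directed ortho-metalation: N-silylation in the flask (9) masks the N–H, n-BuLi/TMEDA then removes the C6 proton, the only position ortho to the carbamate (C4a is substituted) and also ortho to the C7 acetal oxygen, and TMSCl traps the aryllithium (10); brief cold aqueous acid takes off the N-silyl group only.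

Step 6
Reactants: 11 7-(methoxymethoxy)-2,2-dimethyl-6-(trimethylsilyl)chroman-5-yl N-isopropylcarbamate
Product: 13 7-(methoxymethoxy)-2,2-dimethyl-6-(trimethylsilyl)chroman-5-yl trifluoromethanesulfonate, via silyl phenol 12 (not isolated)
Conditions: Et2NH, DBU, MeCN, 40 °C; then PhNTf2, rt
Reagents that add atoms: N-phenylbis(trifluoromethanesulfonimide), O=S(=O)(N(c1ccccc1)S(=O)(=O)C(F)(F)F)C(F)(F)F
Why: Amine base triggers E1cB loss of isopropyl isocyanate from the secondary carbamate (scavenged by Et2NH) to free the phenoxide of 12, which is triflated in the same flask; the conditions do not attack the aryl–silicon bond or the acetal.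

Step 7
Reactants: 14 3-bromo-4,5-dihydroxybenzaldehyde
Product: 15 3-bromo-5-hydroxy-4-methoxybenzaldehyde
Conditions: MeI (1.05 equiv), Li2CO3, DMF, 40 °C
Reagents that add atoms: iodomethane, CI
Why: Chemoselective Williamson methylation: the C4 hydroxyl, para to the formyl group and ortho to bromine, is by far the more acidic, so the weak base ionises only that oxygen and one equivalent of MeI should alkylate it.

Step 8
Reactants: 15 3-bromo-5-hydroxy-4-methoxybenzaldehyde
Product: 16 3-bromo-4-methoxy-5-(methoxymethoxy)benzaldehyde
Conditions: MOMCl, K2CO3, acetone, rt
Reagents that add atoms: chloromethyl methyl ether, COCCl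
Why: Williamson-type acetal protection of the remaining phenol; the MOM ether withstands all later basic and organometallic steps and leaves at the end together with the one on ring A.

Step 9
Reactants: 16 3-bromo-4-methoxy-5-(methoxymethoxy)benzaldehyde; 17 Meldrum's acid (2,2-dimethyl-1,3-dioxane-4,6-dione)
Product: 19 5-[3-bromo-4-methoxy-5-(methoxymethoxy)benzyl]-2,2-dimethyl-1,3-dioxane-4,6-dione, via benzylidene Meldrum's acid 18 (not isolated)
Conditions: Hantzsch ester (diethyl 1,4-dihydro-2,6-dimethylpyridine-3,5-dicarboxylate), L-proline (20 mol %), EtOH, rt
Reagents that add atoms: none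
Why: Organocatalytic three-component reductive alkylation: Knoevenagel condensation gives 18, whose highly electrophilic alkene accepts hydride from the Hantzsch ester in a conjugate transfer hydrogenation; aryl bromide and acetal are untouched, which a catalytic hydrogenation of a cinnamate would not guarantee.

Step 10
Reactants: 19 5-[3-bromo-4-methoxy-5-(methoxymethoxy)benzyl]-2,2-dimethyl-1,3-dioxane-4,6-dione
Product: 20 3-[3-bromo-4-methoxy-5-(methoxymethoxy)phenyl]propanoic acid
Conditions: pyridine/H2O (10:1), 100 °C
Reagents that add atoms: water, O
Why: Hydrolytic opening of the acylal, loss of acetone and decarboxylation of the resulting malonic acid give the propanoic acid directly, so no ester hydrolysis is needed; the buffered medium spares the MOM ether.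

Step 11
Reactants: 20 3-[3-bromo-4-methoxy-5-(methoxymethoxy)phenyl]propanoic acid; 21 prenylboronic acid pinacol ester (4,4,5,5-tetramethyl-2-(3-methylbut-2-enyl)-1,3,2-dioxaborolane)
Product: 22 3-[4-methoxy-3-(methoxymethoxy)-5-(3-methylbut-2-enyl)phenyl]propanoic acid
Conditions: PdCl2(IPent)(3-chloropyridine) (2 mol %; IPent = 1,3-bis[2,6-di(pentan-3-yl)phenyl]imidazol-2-ylidene), 5 M aq. KOH, THF, 70 °C; then aq. citric acid to pH 4
Reagents that add atoms: none
Why: Suzuki–Miyaura coupling of an allylboronate (oxidative addition of the aryl bromide to zerovalent palladium, transmetalation, reductive elimination); the very bulky carbene ligand favours bond formation at the boron-bearing carbon and so the linear prenyl arene, and the acid passes through as its potassium salt.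

Step 12
Reactants: 13 7-(methoxymethoxy)-2,2-dimethyl-6-(trimethylsilyl)chroman-5-yl trifluoromethanesulfonate (1.5 equiv); 22 3-[4-methoxy-3-(methoxymethoxy)-5-(3-methylbut-2-enyl)phenyl]propanoic acid
Product: 24 1-[5-hydroxy-7-(methoxymethoxy)-2,2-dimethylchroman-6-yl]-3-[4-methoxy-3-(methoxymethoxy)-5-(3-methylbut-2-enyl)phenyl]propan-1-one, via chroman-5,6-yne 23 (not isolated)
Conditions: CsF (4 equiv), THF, 125 °C, sealed tube
Reagents that add atoms: none
Why: Fluoride attacks silicon of 13 and triflate leaves from the neighbouring carbon, giving aryne 23, while 22 is converted into its cesium carboxylate in the same flask. The carboxylate oxygen adds to C5, and the C6 aryl anion so formed attacks the ester carbonyl on the neighbouring oxygen through a four-membered alkoxide that opens to the C5 phenoxide and the C6 ketone, a net insertion of the aryne into the acyl–oxygen bond. The closest known reaction type is the fluoride-mediated addition of carboxylic acids to arynes with ortho acyl migration, which gives ortho-hydroxyaryl ketones. No ring is closed and no stereocentre is formed, so no mode of closure or stereocontrol applies. The step needs one orientation of addition: the C7 acetal oxygen withdraws electron density through the sigma bonds and polarises the triple bond so that the nucleophile goes to the remote C5 and the negative charge develops at C6 beside that oxygen. It also needs acyl transfer to outrun protonation of the aryl anion, which the aprotic medium, the high temperature and the proximity of the ester carbonyl should secure. The prenyl alkene is a far poorer partner for the aryne than a carboxylate and should not interfere.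

Step 13
Reactants: 24 1-[5-hydroxy-7-(methoxymethoxy)-2,2-dimethylchroman-6-yl]-3-[4-methoxy-3-(methoxymethoxy)-5-(3-methylbut-2-enyl)phenyl]propan-1-one
Product: 25 1-(5,7-dihydroxy-2,2-dimethylchroman-6-yl)-3-[3-hydroxy-4-methoxy-5-(3-methylbut-2-enyl)phenyl]propan-1-one
Conditions: HCl (1.25 M in MeOH), rt to 40 °C
Reagents that add atoms: none
Why: Acid-catalysed methanolysis of both aryl methoxymethyl acetals; the prenyl group has a methyl ether and not a hydroxyl as its ortho neighbour, so it cannot cyclise, and a trisubstituted alkene adds methanol only slowly under these mild conditions, while the methyl ether and the pyran ether are inert.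

## Compound list

1 | phloroglucinol (benzene-1,3,5-triol) | Oc1cc(O)cc(O)c1 | starting material
2 | 3-methylbut-2-enoic acid | CC(C)=CC(=O)O | starting material
3 | 5,7-dihydroxy-2,2-dimethylchroman-4-one | CC1(C)CC(=O)c2c(O)cc(O)cc2O1 | intermediate
4 | 5-hydroxy-7-(methoxymethoxy)-2,2-dimethylchroman-4-one | CC1(C)CC(=O)c2c(O)cc(OCOC)cc2O1 | intermediate
5 | ethyl 7-(methoxymethoxy)-2,2-dimethyl-4-oxochroman-5-yl carbonate | CCOC(=O)Oc1cc(OCOC)cc2OC(C)(C)CC(=O)c12 | intermediate (not isolated)
6 | 7-(methoxymethoxy)-2,2-dimethyl-2,3-dihydro-5H-chromen-5-one (ortho-quinone methide) | COCOC1=CC(=O)C2=CCC(C)(C)OC2=C1 | intermediate (not isolated)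
7 | 7-(methoxymethoxy)-2,2-dimethylchroman-5-ol | COCOc1cc(O)c2CCC(C)(C)Oc2c1 | intermediate
8 | 7-(methoxymethoxy)-2,2-dimethylchroman-5-yl N-isopropylcarbamate | COCOc1cc(OC(=O)NC(C)C)c2CCC(C)(C)Oc2c1 | intermediate
9 | 7-(methoxymethoxy)-2,2-dimethylchroman-5-yl N-(tert-butyldimethylsilyl)-N-isopropylcarbamate | COCOc1cc(OC(=O)N(C(C)C)[Si](C)(C)C(C)(C)C)c2CCC(C)(C)Oc2c1 | intermediate (not isolated)
10 | 7-(methoxymethoxy)-2,2-dimethyl-6-(trimethylsilyl)chroman-5-yl N-(tert-butyldimethylsilyl)-N-isopropylcarbamate | COCOc1cc2OC(C)(C)CCc2c(OC(=O)N(C(C)C)[Si](C)(C)C(C)(C)C)c1[Si](C)(C)C | intermediate (not isolated)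
11 | 7-(methoxymethoxy)-2,2-dimethyl-6-(trimethylsilyl)chroman-5-yl N-isopropylcarbamate | COCOc1cc2OC(C)(C)CCc2c(OC(=O)NC(C)C)c1[Si](C)(C)C | intermediate
12 | 7-(methoxymethoxy)-2,2-dimethyl-6-(trimethylsilyl)chroman-5-ol | COCOc1cc2OC(C)(C)CCc2c(O)c1[Si](C)(C)C | intermediate (not isolated)
13 | 7-(methoxymethoxy)-2,2-dimethyl-6-(trimethylsilyl)chroman-5-yl trifluoromethanesulfonate | COCOc1cc2OC(C)(C)CCc2c(OS(=O)(=O)C(F)(F)F)c1[Si](C)(C)C | intermediate
14 | 3-bromo-4,5-dihydroxybenzaldehyde | O=Cc1cc(O)c(O)c(Br)c1 | starting material
15 | 3-bromo-5-hydroxy-4-methoxybenzaldehyde | COc1c(O)cc(C=O)cc1Br | intermediate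
16 | 3-bromo-4-methoxy-5-(methoxymethoxy)benzaldehyde | COCOc1cc(C=O)cc(Br)c1OC | intermediate
17 | Meldrum's acid (2,2-dimethyl-1,3-dioxane-4,6-dione) | CC1(C)OC(=O)CC(=O)O1 | starting material
18 | 5-[3-bromo-4-methoxy-5-(methoxymethoxy)benzylidene]-2,2-dimethyl-1,3-dioxane-4,6-dione | COCOc1cc(C=C2C(=O)OC(C)(C)OC2=O)cc(Br)c1OC | intermediate (not isolated)
19 | 5-[3-bromo-4-methoxy-5-(methoxymethoxy)benzyl]-2,2-dimethyl-1,3-dioxane-4,6-dione | COCOc1cc(CC2C(=O)OC(C)(C)OC2=O)cc(Br)c1OC | intermediate
20 | 3-[3-bromo-4-methoxy-5-(methoxymethoxy)phenyl]propanoic acid | COCOc1cc(CCC(=O)O)cc(Br)c1OC | intermediate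
21 | prenylboronic acid pinacol ester (4,4,5,5-tetramethyl-2-(3-methylbut-2-enyl)-1,3,2-dioxaborolane) | CC(C)=CCB1OC(C)(C)C(C)(C)O1 | starting material
22 | 3-[4-methoxy-3-(methoxymethoxy)-5-(3-methylbut-2-enyl)phenyl]propanoic acid | COCOc1cc(CCC(=O)O)cc(CC=C(C)C)c1OC | intermediate
23 | 7-(methoxymethoxy)-2,2-dimethyl-5,6-didehydrochroman (chroman-5,6-yne) | COCOC1=CC2=C(CCC(C)(C)O2)C#C1 | intermediate (not isolated)
24 | 1-[5-hydroxy-7-(methoxymethoxy)-2,2-dimethylchroman-6-yl]-3-[4-methoxy-3-(methoxymethoxy)-5-(3-methylbut-2-enyl)phenyl]propan-1-one | COCOc1cc2OC(C)(C)CCc2c(O)c1C(=O)CCc1cc(OCOC)c(OC)c(CC=C(C)C)c1 | intermediate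
25 | 1-(5,7-dihydroxy-2,2-dimethylchroman-6-yl)-3-[3-hydroxy-4-methoxy-5-(3-methylbut-2-enyl)phenyl]propan-1-one | COc1c(O)cc(CCC(=O)c2c(O)cc3c(c2O)CCC(C)(C)O3)cc1CC=C(C)C | target

## Step count and weak points

Total: 13 steps. Longest linear sequence: 8 steps (steps 1 to 6, then 12 and 13); the ring B branch is 5 steps (7 to 11) before the union.

**Step 12 (key step).** The most likely failure is protonation of the C6 aryl anion before it reaches the ester carbonyl, so that the sequence stops at O-arylation. Bifluoride formed from the acid is a proton source, and the anion is flanked by two oxygens. Other risks are partial loss of orientation in the carboxylate addition, because C5 is crowded by the C4 methylene; consumption of the aryne by an ene reaction with the prenyl group; and O-arylation of the product phenoxide.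

Fallback: set out from 8 and 22 and reach the same bond by directed metalation instead of an aryne. Acid 22 is converted (carbonyldiimidazole, then N,O-dimethylhydroxylamine hydrochloride) into the Weinreb amide N-methoxy-N-methyl-3-[4-methoxy-3-(methoxymethoxy)-5-(3-methylbut-2-enyl)phenyl]propanamide F1. Carbamate 8 is N-silylated to 9 and lithiated at C6 exactly as in step 5, and the aryllithium is quenched with F1 at −78 °C. Aqueous work-up should give the ketone 6-{3-[4-methoxy-3-(methoxymethoxy)-5-(3-methylbut-2-enyl)phenyl]propanoyl}-7-(methoxymethoxy)-2,2-dimethylchroman-5-yl N-isopropylcarbamate F2. Et2NH and DBU in MeCN then remove the carbamate, and the route is rejoined at 24.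

**Step 5.** Possible failures are metalation at C8 (between the acetal oxygen and O1) in competition with C6; cleavage of the aryl acetal by the silyl triflate during N-silylation; and 1,3-shift of the carbamoyl group to carbon if the aryllithium warms before it is silylated.

Fallback: set out from 7 with a tertiary carbamate that needs no silyl triflate. Diethylcarbamoyl chloride and NaH give 7-(methoxymethoxy)-2,2-dimethylchroman-5-yl N,N-diethylcarbamate F3. s-BuLi/TMEDA at −78 °C followed by TMSCl gives 7-(methoxymethoxy)-2,2-dimethyl-6-(trimethylsilyl)chroman-5-yl N,N-diethylcarbamate F4. LiAlH4 in THF cleaves the carbamate to phenol 12, where the route is rejoined; 12 is triflated with PhNTf2 as in the second half of step 6 to give 13.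

**Step 11.** Possible failures are transfer of the allyl unit through its tertiary carbon, giving the 1,1-dimethylallyl arene, and protodeboronation of 21 in hot aqueous KOH before coupling.

Fallback: set out from 20 and introduce the side chain in two stages. A Stille coupling with allyltributylstannane (Pd(PPh3)4, toluene, 100 °C), which has no regiochemical ambiguity, gives 3-[3-allyl-4-methoxy-5-(methoxymethoxy)phenyl]propanoic acid F5. Cross-metathesis with 2-methylbut-2-ene (second-generation Grubbs catalyst, CH2Cl2, 40 °C) converts the allyl into the prenyl group and rejoins the route at 22.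

**Step 3.** Possible failures are hydrolysis of carbonate 5 before hydride delivery, so that the reduction stops at the benzylic alcohol, or dimerisation or hydration of 6 in place of its reduction.

Fallback: set out from 4 and remove the oxygen by hydrogenolysis. NaBH4 in MeOH gives racemic 7-(methoxymethoxy)-2,2-dimethylchroman-4,5-diol F6, and H2 over Pd/C in EtOH cleaves the electron-rich benzylic C–O bond to rejoin the route at 7. No alkene is present at this stage, so hydrogenation is harmless.

## Further compounds

F1 | step 12 | N-methoxy-N-methyl-3-[4-methoxy-3-(methoxymethoxy)-5-(3-methylbut-2-enyl)phenyl]propanamide | COCOc1cc(CCC(=O)N(C)OC)cc(CC=C(C)C)c1OC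
F2 | step 12 | 6-{3-[4-methoxy-3-(methoxymethoxy)-5-(3-methylbut-2-enyl)phenyl]propanoyl}-7-(methoxymethoxy)-2,2-dimethylchroman-5-yl N-isopropylcarbamate | COCOc1cc2OC(C)(C)CCc2c(OC(=O)NC(C)C)c1C(=O)CCc1cc(OCOC)c(OC)c(CC=C(C)C)c1
F3 | step 5 | 7-(methoxymethoxy)-2,2-dimethylchroman-5-yl N,N-diethylcarbamate | COCOc1cc(OC(=O)N(CC)CC)c2CCC(C)(C)Oc2c1
F4 | step 5 | 7-(methoxymethoxy)-2,2-dimethyl-6-(trimethylsilyl)chroman-5-yl N,N-diethylcarbamate | COCOc1cc2OC(C)(C)CCc2c(OC(=O)N(CC)CC)c1[Si](C)(C)C
F5 | step 11 | 3-[3-allyl-4-methoxy-5-(methoxymethoxy)phenyl]propanoic acid | COCOc1cc(CCC(=O)O)cc(CC=C)c1OC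
F6 | step 3 | 7-(methoxymethoxy)-2,2-dimethylchroman-4,5-diol (racemic) | COCOc1cc(O)c2C(O)CC(C)(C)Oc2c1
A1 | alternative 1 | 5,7-dimethoxy-2,2-dimethylchroman-6-carbaldehyde | COc1cc2OC(C)(C)CCc2c(OC)c1C=O
A2 | alternative 1 | 3-[(dimethylamino)methyl]-4-hydroxy-2,6-dimethoxybenzaldehyde | COc1cc(O)c(CN(C)C)c(OC)c1C=O
A3 | alternative 1 | isobutene (2-methylpropene) | CC(C)=C
A4 | alternative 2 | 1-(5,7-dihydroxy-2,2-dimethyl-2H-chromen-6-yl)-3-[3-hydroxy-4-methoxy-5-(3-methylbut-2-enyl)phenyl]propan-1-one | COc1c(O)cc(CCC(=O)c2c(O)cc3OC(C)(C)C=Cc3c2O)cc1CC=C(C)C
A5 | alternative 2 | 1-[2,6-dihydroxy-4-(2-methylbut-3-yn-2-yloxy)phenyl]-3-[3-hydroxy-4-methoxy-5-(3-methylbut-2-enyl)phenyl]propan-1-one | COc1c(O)cc(CCC(=O)c2c(O)cc(OC(C)(C)C#C)cc2O)cc1CC=C(C)C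
A6 | alternative 3 | 4-bromo-2-(3-hydroxy-3-methylbutyl)-3,5-dimethoxyphenol | CC(C)(O)CCc1c(O)cc(OC)c(Br)c1OC
A7 | alternative 3 | 6-bromo-5,7-dimethoxychroman-2-one | COc1cc2OC(=O)CCc2c(OC)c1Br
A8 | alternative 3 | 6-bromo-5,7-dimethoxy-2,2-dimethylchroman | COc1cc2OC(C)(C)CCc2c(OC)c1Br
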